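The data are calculated for substances that don't exist; scatter was added.

Which ends with the longer chains, Monday's flask or Sunday's, and how long are they?

the same everywhere: free monomer 0.050 M

| charge | transfer agent | protic impurity | initiator | remark | time |
|---|---|---|---|---|---|
| blue | 0.015 M | 0.015 M | 0.39 mol% | run made earlier |  |
| ochre | 0.015 M | 0.015 M | 1.8 mol% | run made earlier |  |
| Monday's | 0.0150 M | 0.0150 M | 0.5 mol% |  | 10 min |
| Sunday's | 0.0150 M | 0.0150 M | 2 mol% |  | 10 min |

| run | time / min | monomer in chains / % |
|---|---|---|
| blue | 0.500 | 1.0 |
| blue | 1.33 | 2.5 |
| blue | 2.50 | 4.4 |
| blue | 4.00 | 6.5 |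
| blue | 5.00 | 8.8 |
| blue | 8.00 | 12.8 |
| ochre | 0.500 | 2.2 |
| ochre | 1.00 | 5.2 |
| ochre | 1.50 | 10.3 |
| ochre | 2.50 | 17.3 |
| ochre | 4.00 | 26.8 |
| ochre | 8.00 | 43.9 |

(scatter of a reading: 0.5 percentage points)

- the average divides the monomer in chains by the number of chains begun, living and dead together
- the earlier runs do not show the number of chains; that part of a forecast is a guess

1. which of the two ends with the longer chains by the average number of monomer units in a chain (chains begun, living or dead) ("neither" if they lie within 10%) (Monday's / Sunday's / neither)
2. average number of monomer units in a chain (chains begun, living or dead) at the end, Monday's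
3. average number of monomer units in a chain (chains begun, living or dead) at the end, Sunday's

The average is a quotient, so we reckon its top and bottom apart. For the bottom we commit to a guess that the runs cannot test: we count one chain per initiator charged and none from the transfer agent. Monomer charged per initiator charged is then 50.0 in Sunday's and 200 in Monday's. We call this the target length, the usual term being target degree of polymerization. So:

length = share of the charged free monomer in chains × target length

For the top we treat the free monomer as pseudo-first-order, with a rate constant proportional to the initiator. The last readings give 0.0171 min⁻¹ in the blue run and 0.0723 min⁻¹ in the ochre run. Their ratio of 4.23 stands against 4.62 in initiator, which is near enough for a short step from each run to its nearest flask.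

Monday's, from blue: rate constant 0.0219 min⁻¹, share at 10 min 19.7%, length 39.4

Sunday's, from ochre: rate constant 0.0803 min⁻¹, share at 10 min 55.2%, length 27.6

We therefore expect Monday's chains to be longer by a factor of 1.43, well outside the 10% margin. On a repeat, the reading to watch is the monomer in chains at 10 min.

The forecast also names Monday's, but with shorter chains than ours: 29 for Monday's and 22 for Sunday's. Its ground for the difference is a guess, “Transfer adds chains per monomer consumed”.

The flask gives Monday's, with 37.6 for Monday's and 25.8 for Sunday's.

    free monomer + initiator → spent initiator (k = 0.110 M⁻¹ min⁻¹)
    living end + transfer agent → dead chain (kL = 2.80 M⁻¹ min⁻¹)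
    protic impurity + free monomer → quenched substrate (k = 12.0 M⁻¹ min⁻¹)
    free monomer + initiator → living end + monomer in chains (k = 24.0 M⁻¹ min⁻¹)
    free monomer + living end → monomer in chains + living end, rate k5*[living end]*[free monomer] (k = 150 M⁻¹ min⁻¹)

In Monday's at 10.0 min, living end and dead chain together stand at 2.49 × 10⁻⁴ M, against 2.50 × 10⁻⁴ M of initiator charged, and a dead chain here is a former living end. Sunday's 51.1% in chains, times the target length 50.0 and divided by the 99.2% of charged initiator that began chains, gives 25.8. A neighbour of Sunday's, charged with 0.020 M of free monomer, keeps that target length but holds 18.9% in chains, with 91.5% of its charged initiator having begun chains, and so ends at a length of 10.3.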